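**Plan**

- Retrosynthesis cuts, in this order: the O1–C2 ether bond of the pyran ring, the C4a–C8a bond of ring A, the C5–OMe bond, the C6–C7 bond, the C4–C4a bond and the two C8–prenyl bonds.
- Forward: dimethyl malonate is diprenylated and turned into a half-ester chloride, and a bis-silylated 1,3-diol alkyne is built from the hydroxy ester. The two are joined at C6–C7 and methanol is added to the ynone. Ring A is then closed on the open chain, the pyran ring is closed, and the last silyl group is removed.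
- Ring A is a masked 1,3,5-triketone: C4a is γ to the C7 carbonyl through the C5 methyl enol ether, C8a is a carboxyl-level carbon beside quaternary C8, and C6 is vinylic. The only acidic carbon is therefore C4a, and the only electrophile it can reach is C8a, through a six-membered ring.
- Stereochemistry: C2 comes from ethyl (R)-3-hydroxy-3-phenylpropanoate and is inverted to (S) in the Mitsunobu ring closure. C4 is set 1,3-syn to it by a reagent-controlled allenylboration and is (S) in the target.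

Key step: step 10

Assumption: the α-pinene-derived allenylborane is taken to prefer the same aldehyde face as the corresponding allylborane; atoms carry flavan numbering (O1, C2 to C8a) throughout.

**Route**

Step 1
Reactants: 1 dimethyl malonate; 2 prenyl bromide (2.2 equiv)
Product: 3 dimethyl 2,2-bis(3-methylbut-2-en-1-yl)malonate
Conditions: NaH (2.2 equiv), THF/DMF, 0 °C → rt
Reagents that add atoms: none
Why: Double malonic ester alkylation (SN2 on a primary allylic bromide) of the doubly activated methylene should install both prenyl groups on the carbon that becomes quaternary C8.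

Step 2
Reactants: 3 dimethyl 2,2-bis(3-methylbut-2-en-1-yl)malonate
Product: 4 2-(methoxycarbonyl)-5-methyl-2-(3-methylbut-2-en-1-yl)hex-4-enoic acid
Conditions: KOH (1.05 equiv), MeOH/H2O, rt → 40 °C; then aq. HCl
Reagents that add atoms: potassium hydroxide, [K+].[OH-]
Why: Monosaponification of a dialkylmalonate should stop at the half ester, because the carboxylate formed first shields the remaining hindered ester from hydroxide.

Step 3
Reactants: 4 2-(methoxycarbonyl)-5-methyl-2-(3-methylbut-2-en-1-yl)hex-4-enoic acid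
Product: 5 methyl 2-(chlorocarbonyl)-5-methyl-2-(3-methylbut-2-en-1-yl)hex-4-enoate
Conditions: (COCl)2, DMF (cat.), CH2Cl2, 0 °C → rt; used crude
Reagents that add atoms: oxalyl chloride, O=C(Cl)C(=O)Cl
Why: Acid chloride formation through the Vilsmeier-type chloroiminium species should be clean, since the acid has no α-hydrogen (no ketene) and the short cold reaction spares the prenyl alkenes from HCl.

Step 4
Reactants: 6 ethyl (R)-3-hydroxy-3-phenylpropanoate
Product: 7 ethyl (R)-3-phenyl-3-(triethylsilyloxy)propanoate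
Conditions: Et3SiCl, imidazole, CH2Cl2, 0 °C → rt
Reagents that add atoms: chlorotriethylsilane, CC[Si](Cl)(CC)CC
Why: Imidazole-promoted O-silylation protects the chiral-pool C2 carbinol as a triethylsilyl ether, which can later be cleaved in the presence of a tert-butyldimethylsilyl ether, without touching the stereocentre.

Step 5
Reactants: 7 ethyl (R)-3-phenyl-3-(triethylsilyloxy)propanoate
Product: 8 (R)-3-phenyl-3-(triethylsilyloxy)propanal
Conditions: i-Bu2AlH (1.1 equiv), CH2Cl2, −78 °C; aq. KNaC4H4O6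
Reagents that add atoms: none
Why: Partial ester reduction should stop at the aldehyde, because the aluminium hemiacetal, stabilised by the β-oxygen, survives at −78 °C until work-up.

Step 6
Reactants: 8 (R)-3-phenyl-3-(triethylsilyloxy)propanal; 9 propargyl bromide
Product: 12 (1R,3R)-1-phenyl-1-(triethylsilyloxy)hex-5-yn-3-ol, via allenylmagnesium bromide 10 (not isolated), via B-allenyldiisopinocampheylborane 11 (not isolated)
Conditions: 9, Mg, HgCl2 (cat.), Et2O, 0 °C; (+)-Ipc2BOMe [from (−)-α-pinene], Et2O, −78 °C → rt; then 8, −100 → −78 °C; NaOH, H2O2, 0 °C → rt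
Reagents that add atoms: none
Why: In this asymmetric allenylboration (propargyl transfer through a cyclic six-membered SE2′ transition state) the borane from (−)-α-pinene should deliver the propargyl group to the Re face of the aldehyde under reagent control, overriding the weak bias of the β-silyloxy centre and setting C4 1,3-syn to C2 [(3R) in 12, (S) in the target once C5 carries oxygen and the CIP order changes].

Step 7
Reactants: 12 (1R,3R)-1-phenyl-1-(triethylsilyloxy)hex-5-yn-3-ol
Product: 13 (4R,6R)-4-(tert-butyldimethylsilyloxy)-6-phenyl-6-(triethylsilyloxy)hex-1-yne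
Conditions: t-BuMe2SiOTf, 2,6-lutidine, CH2Cl2, −78 → 0 °C
Reagents that add atoms: tert-butyldimethylsilyl trifluoromethanesulfonate, CC(C)(C)[Si](C)(C)OS(=O)(=O)C(F)(F)F
Why: Silyl triflate with a hindered pyridine base silylates the secondary C4 carbinol quickly and without acid, so the triethylsilyl ether is retained and the two oxygens stay differentiated.

Step 8
Reactants: 13 (4R,6R)-4-(tert-butyldimethylsilyloxy)-6-phenyl-6-(triethylsilyloxy)hex-1-yne; 5 methyl 2-(chlorocarbonyl)-5-methyl-2-(3-methylbut-2-en-1-yl)hex-4-enoate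
Product: 14 methyl (7R,9R)-7-(tert-butyldimethylsilyloxy)-2,2-bis(3-methylbut-2-en-1-yl)-3-oxo-9-phenyl-9-(triethylsilyloxy)non-4-ynoate
Conditions: PdCl2(PPh3)2 (2 mol %), CuI (4 mol %), Et3N, THF, rt
Reagents that add atoms: none
Why: In this acyl Sonogashira coupling the copper acetylide formed in situ transmetalates to the acylpalladium species from the acid chloride, forming C6–C7 under conditions mild enough to leave the methyl ester and both silyl ethers alone (the acid chloride has no α-hydrogen and cannot form a ketene with Et3N).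

Step 9
Reactants: 14 methyl (7R,9R)-7-(tert-butyldimethylsilyloxy)-2,2-bis(3-methylbut-2-en-1-yl)-3-oxo-9-phenyl-9-(triethylsilyloxy)non-4-ynoate
Product: 15 methyl (4E,7S,9R)-7-(tert-butyldimethylsilyloxy)-5-methoxy-2,2-bis(3-methylbut-2-en-1-yl)-3-oxo-9-phenyl-9-(triethylsilyloxy)non-4-enoate
Conditions: MeOH, PMe3 (10 mol %), CH2Cl2, 0 °C → rt
Reagents that add atoms: methanol, CO
Why: Phosphine-catalysed conjugate (oxa-Michael) addition of methanol to the ynone places the methoxy group on β-carbon C5, and under these reversible conditions the thermodynamically preferred (E)-β-methoxy enone (OMe trans to the acyl group, C4a cis to C7) should result, so no selective O-methylation is needed later.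

Step 10
Reactants: 15 methyl (4E,7S,9R)-7-(tert-butyldimethylsilyloxy)-5-methoxy-2,2-bis(3-methylbut-2-en-1-yl)-3-oxo-9-phenyl-9-(triethylsilyloxy)non-4-enoate
Product: 17 5-hydroxy-3-methoxy-6,6-bis(3-methylbut-2-en-1-yl)-4-[(1S,3R)-1-(tert-butyldimethylsilyloxy)-3-phenyl-3-(triethylsilyloxy)propyl]cyclohexa-2,4-dien-1-one, via lithium dienolate 16 (not isolated)
Conditions: LiN(SiMe3)2 (3 equiv), THF (0.02 M), −78 → −20 °C; then AcOH
Reagents that add atoms: none
Why: LiN(SiMe3)2 reversibly removes a C4a–H (the only acidic C–H, since C8 is quaternary and C6 vinylic) to give the extended dienolate 16, whose γ-carbon C4a adds to the C8a ester carbonyl; loss of methoxide and immediate deprotonation of the new vinylogous β-diketone to a delocalised, phloroglucinolate-like anion make the condensation irreversible. The closest known reaction type is the Dieckmann (intramolecular Claisen) condensation run through the vinylogous γ-enolate of a β-alkoxy enone, the laboratory counterpart of polyketide phloroglucinol ring closure. Ring A closes in the 6-exo-trig mode at the ester carbonyl, whereas attack through C6 or through the enolate oxygen would need a four-membered ring. No stereocentre is created (C4a ends sp2) and C2 and C4 are not touched. The step needs γ-selectivity, a dienolate geometry that brings C8a to C4a, and survival of the C4 silyloxy group: ring size secures the first; the (E)-enol ether (C4a cis to C7) together with proton exchange through HN(SiMe3)2, which lets the rotamer with C8 syn to C5 form and be drained by cyclisation, secures the second; the low temperature holds back β-elimination. The non-nucleophilic amide base also avoids retro-Claisen cleavage at C7–C8, which an alkoxide base would invite.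

Step 11
Reactants: 17 5-hydroxy-3-methoxy-6,6-bis(3-methylbut-2-en-1-yl)-4-[(1S,3R)-1-(tert-butyldimethylsilyloxy)-3-phenyl-3-(triethylsilyloxy)propyl]cyclohexa-2,4-dien-1-one
Product: 18 4-[(1S,3R)-1-(tert-butyldimethylsilyloxy)-3-hydroxy-3-phenylpropyl]-5-hydroxy-3-methoxy-6,6-bis(3-methylbut-2-en-1-yl)cyclohexa-2,4-dien-1-one
Conditions: HF·pyridine, pyridine, THF, 0 °C
Reagents that add atoms: none
Why: Selective desilylation relies on the much faster cleavage of the less hindered triethylsilyl ether than of the tert-butyldimethylsilyl ether, and the pyridine buffer should spare the methyl enol ether and prevent acid-driven cyclodehydration at C2.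

Step 12
Reactants: 18 4-[(1S,3R)-1-(tert-butyldimethylsilyloxy)-3-hydroxy-3-phenylpropyl]-5-hydroxy-3-methoxy-6,6-bis(3-methylbut-2-en-1-yl)cyclohexa-2,4-dien-1-one
Product: 19 (2S,4S)-4-(tert-butyldimethylsilyloxy)-5-methoxy-8,8-bis(3-methylbut-2-en-1-yl)-2-phenyl-3,4-dihydro-2H-chromen-7(8H)-one
Conditions: PPh3, DIAD, THF, 0 °C → rt
Reagents that add atoms: none
Why: In this intramolecular Mitsunobu etherification the acidic C8a enol (a vinylogous acid) protonates the betaine and its oxygen displaces the C2 oxyphosphonium by SN2 with inversion (R → S), closing the pyran ring 6-exo-tet; only the C8a oxygen can reach C2, the C5 oxygen is capped as its methyl ether, and the silylated C4 oxygen cannot be activated.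

Step 13
Reactants: 19 (2S,4S)-4-(tert-butyldimethylsilyloxy)-5-methoxy-8,8-bis(3-methylbut-2-en-1-yl)-2-phenyl-3,4-dihydro-2H-chromen-7(8H)-one
Product: 20 pongaflavanol, (2S,4S)-4-hydroxy-5-methoxy-8,8-bis(3-methylbut-2-en-1-yl)-2-phenyl-3,4-dihydro-2H-chromen-7(8H)-one
Conditions: Bu4NF, AcOH, THF, 0 °C → rt
Reagents that add atoms: none
Why: Fluoride-mediated desilylation, buffered with acetic acid to suppress base-induced elimination at C4, frees the C4 hydroxyl without touching either stereocentre and should give the 2,4-cis (2S,4S) flavanol.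

**Compound list**

1 | dimethyl malonate | COC(=O)CC(=O)OC | starting material
2 | prenyl bromide (1-bromo-3-methylbut-2-ene) | CC(C)=CCBr | starting material
3 | dimethyl 2,2-bis(3-methylbut-2-en-1-yl)malonate | COC(=O)C(CC=C(C)C)(CC=C(C)C)C(=O)OC | intermediate
4 | 2-(methoxycarbonyl)-5-methyl-2-(3-methylbut-2-en-1-yl)hex-4-enoic acid | COC(=O)C(CC=C(C)C)(CC=C(C)C)C(=O)O | intermediate
5 | methyl 2-(chlorocarbonyl)-5-methyl-2-(3-methylbut-2-en-1-yl)hex-4-enoate | COC(=O)C(CC=C(C)C)(CC=C(C)C)C(=O)Cl | intermediate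
6 | ethyl (R)-3-hydroxy-3-phenylpropanoate | CCOC(=O)C[C@@H](O)c1ccccc1 | starting material
7 | ethyl (R)-3-phenyl-3-(triethylsilyloxy)propanoate | CCOC(=O)C[C@@H](O[Si](CC)(CC)CC)c1ccccc1 | intermediate
8 | (R)-3-phenyl-3-(triethylsilyloxy)propanal | O=CC[C@@H](O[Si](CC)(CC)CC)c1ccccc1 | intermediate
9 | propargyl bromide | C#CCBr | starting material
10 | allenylmagnesium bromide | C=C=C[Mg]Br | intermediate
11 | B-allenyldiisopinocampheylborane from (−)-α-pinene | C=C=CB([C@H]1C[C@H]2C[C@H](C2(C)C)[C@@H]1C)[C@H]1C[C@H]2C[C@H](C2(C)C)[C@@H]1C | intermediate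
12 | (1R,3R)-1-phenyl-1-(triethylsilyloxy)hex-5-yn-3-ol | C#CC[C@@H](O)C[C@@H](O[Si](CC)(CC)CC)c1ccccc1 | intermediate
13 | (4R,6R)-4-(tert-butyldimethylsilyloxy)-6-phenyl-6-(triethylsilyloxy)hex-1-yne | C#CC[C@@H](O[Si](C)(C)C(C)(C)C)C[C@@H](O[Si](CC)(CC)CC)c1ccccc1 | intermediate
14 | methyl (7R,9R)-7-(tert-butyldimethylsilyloxy)-2,2-bis(3-methylbut-2-en-1-yl)-3-oxo-9-phenyl-9-(triethylsilyloxy)non-4-ynoate | COC(=O)C(CC=C(C)C)(CC=C(C)C)C(=O)C#CC[C@@H](O[Si](C)(C)C(C)(C)C)C[C@@H](O[Si](CC)(CC)CC)c1ccccc1 | intermediate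
15 | methyl (4E,7S,9R)-7-(tert-butyldimethylsilyloxy)-5-methoxy-2,2-bis(3-methylbut-2-en-1-yl)-3-oxo-9-phenyl-9-(triethylsilyloxy)non-4-enoate | COC(=O)C(CC=C(C)C)(CC=C(C)C)C(=O)/C=C(/OC)C[C@@H](O[Si](C)(C)C(C)(C)C)C[C@@H](O[Si](CC)(CC)CC)c1ccccc1 | intermediate
16 | lithium (3E,5E)-dienolate of 15 (C4a deprotonated; lithium 7-(tert-butyldimethylsilyloxy)-1,5-dimethoxy-2,2-bis(3-methylbut-2-en-1-yl)-1-oxo-9-phenyl-9-(triethylsilyloxy)nona-3,5-dien-3-olate) | COC(=O)C(CC=C(C)C)(CC=C(C)C)/C(O[Li])=C\C(OC)=C/[C@@H](O[Si](C)(C)C(C)(C)C)C[C@@H](O[Si](CC)(CC)CC)c1ccccc1 | intermediate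
17 | 5-hydroxy-3-methoxy-6,6-bis(3-methylbut-2-en-1-yl)-4-[(1S,3R)-1-(tert-butyldimethylsilyloxy)-3-phenyl-3-(triethylsilyloxy)propyl]cyclohexa-2,4-dien-1-one | COC1=CC(=O)C(CC=C(C)C)(CC=C(C)C)C(O)=C1[C@@H](O[Si](C)(C)C(C)(C)C)C[C@@H](O[Si](CC)(CC)CC)c1ccccc1 | intermediate
18 | 4-[(1S,3R)-1-(tert-butyldimethylsilyloxy)-3-hydroxy-3-phenylpropyl]-5-hydroxy-3-methoxy-6,6-bis(3-methylbut-2-en-1-yl)cyclohexa-2,4-dien-1-one | COC1=CC(=O)C(CC=C(C)C)(CC=C(C)C)C(O)=C1[C@@H](O[Si](C)(C)C(C)(C)C)C[C@@H](O)c1ccccc1 | intermediate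
19 | (2S,4S)-4-(tert-butyldimethylsilyloxy)-5-methoxy-8,8-bis(3-methylbut-2-en-1-yl)-2-phenyl-3,4-dihydro-2H-chromen-7(8H)-one | COC1=CC(=O)C(CC=C(C)C)(CC=C(C)C)C2=C1[C@@H](O[Si](C)(C)C(C)(C)C)C[C@@H](c1ccccc1)O2 | intermediate
20 | pongaflavanol, (2S,4S)-4-hydroxy-5-methoxy-8,8-bis(3-methylbut-2-en-1-yl)-2-phenyl-3,4-dihydro-2H-chromen-7(8H)-one | COC1=CC(=O)C(CC=C(C)C)(CC=C(C)C)C2=C1[C@@H](O)C[C@@H](c1ccccc1)O2 | target

**Count**

Total steps: 13. Longest linear sequence: 10 steps (6 → 20, steps 4 to 13).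

**Steps most likely to fail**

1. Step 10. Ring closure onto the neopentyl-type ester may be slower than β-elimination of the C4 silyloxide from the dienolate, or the dienolate may stay in the geometry about C6–C7 that keeps C8a away from C4a.
Fallback: form the same C4a–C8a bond at the aldehyde oxidation level, where closure should be fast at −78 °C, and oxidise afterwards. It sets out from 3 (and uses 13) and returns at 17.
LiAlH4 reduction of 3 should give 2,2-bis(3-methylbut-2-en-1-yl)propane-1,3-diol F1. Monoalkylation (NaH, 4-methoxybenzyl chloride, Bu4NI cat.) should give 3-[(4-methoxybenzyl)oxy]-2,2-bis(3-methylbut-2-en-1-yl)propan-1-ol F2, and Dess–Martin oxidation the aldehyde 3-[(4-methoxybenzyl)oxy]-2,2-bis(3-methylbut-2-en-1-yl)propanal F3.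
Addition of the lithium acetylide of 13 (n-BuLi, THF, −78 °C) should give the propargylic alcohol (7R,9R)-7-(tert-butyldimethylsilyloxy)-1-[(4-methoxybenzyl)oxy]-2,2-bis(3-methylbut-2-en-1-yl)-9-phenyl-9-(triethylsilyloxy)non-4-yn-3-ol F4. Dess–Martin oxidation should give the ynone (7R,9R)-7-(tert-butyldimethylsilyloxy)-1-[(4-methoxybenzyl)oxy]-2,2-bis(3-methylbut-2-en-1-yl)-9-phenyl-9-(triethylsilyloxy)non-4-yn-3-one F5. Methanol addition as in step 9 should give (4E,7S,9R)-7-(tert-butyldimethylsilyloxy)-5-methoxy-1-[(4-methoxybenzyl)oxy]-2,2-bis(3-methylbut-2-en-1-yl)-9-phenyl-9-(triethylsilyloxy)non-4-en-3-one F6.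
DDQ in buffered CH2Cl2/water should remove the benzyl ether to give (4E,7S,9R)-7-(tert-butyldimethylsilyloxy)-1-hydroxy-5-methoxy-2,2-bis(3-methylbut-2-en-1-yl)-9-phenyl-9-(triethylsilyloxy)non-4-en-3-one F7. Dess–Martin oxidation should give the non-enolisable keto aldehyde (4E,7S,9R)-7-(tert-butyldimethylsilyloxy)-5-methoxy-2,2-bis(3-methylbut-2-en-1-yl)-3-oxo-9-phenyl-9-(triethylsilyloxy)non-4-enal F8.
LiN(SiMe3)2 at −78 °C should then trigger an intramolecular vinylogous aldol addition of C4a to the aldehyde, giving 5-hydroxy-3-methoxy-6,6-bis(3-methylbut-2-en-1-yl)-4-[(1S,3R)-1-(tert-butyldimethylsilyloxy)-3-phenyl-3-(triethylsilyloxy)propyl]cyclohex-2-en-1-one F9. Dess–Martin oxidation of its ring carbinol and enolisation give 17.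

2. Step 6. Facial control in the allenylboration may be incomplete, because the reagent must dominate the resident β-silyloxy centre, and some allenyl instead of propargyl transfer may occur.
Fallback: set C4 by substrate control and differentiate the two hydroxyls through a lactone. It sets out from 6 and returns at 13, bypassing steps 4 to 7.
Claisen condensation of 6 with the lithium enolate of tert-butyl acetate (LDA, THF, −78 → −30 °C, excess) should give tert-butyl (R)-5-hydroxy-3-oxo-5-phenylpentanoate F10. Narasaka–Prasad reduction (Et2BOMe, NaBH4, THF/MeOH, −78 °C) should give the syn diol tert-butyl (3S,5R)-3,5-dihydroxy-5-phenylpentanoate F11.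
CF3CO2H in CH2Cl2 should lactonise it through the benzylic hydroxyl to (4S,6R)-4-hydroxy-6-phenyltetrahydro-2H-pyran-2-one F12, leaving only the future C4 hydroxyl free. Silylation (t-BuMe2SiCl, imidazole, DMF) should give (4S,6R)-4-(tert-butyldimethylsilyloxy)-6-phenyltetrahydro-2H-pyran-2-one F13, and i-Bu2AlH at −78 °C the lactol (4S,6R)-4-(tert-butyldimethylsilyloxy)-6-phenyltetrahydro-2H-pyran-2-ol F14.
Ohira–Bestmann alkynylation (dimethyl 1-diazo-2-oxopropylphosphonate, K2CO3, MeOH) should give (1R,3R)-3-(tert-butyldimethylsilyloxy)-1-phenylhex-5-yn-1-ol F15. Silylation with Et3SiCl and imidazole gives 13.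

3. Step 8. Acylation with the α-quaternary acid chloride may be sluggish, so that oxidative alkyne homocoupling and decarbonylation or decomposition of the acid chloride take over.
Fallback: replace the acylation by acetylide addition to an aldehyde followed by oxidation. It sets out from 5 (and uses 13) and returns at 14.
Reduction of 5 with LiAlH(O-t-Bu)3 (THF, −78 °C) should give the aldehyde ester methyl 2-formyl-5-methyl-2-(3-methylbut-2-en-1-yl)hex-4-enoate F16. The lithium acetylide of 13 (n-BuLi, THF, −78 °C) should add to the aldehyde and leave the hindered ester alone, giving methyl (7R,9R)-7-(tert-butyldimethylsilyloxy)-3-hydroxy-2,2-bis(3-methylbut-2-en-1-yl)-9-phenyl-9-(triethylsilyloxy)non-4-ynoate F17 as a mixture of C3 epimers. Dess–Martin oxidation gives 14.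

**Further compounds**

F1 | step 10 | 2,2-bis(3-methylbut-2-en-1-yl)propane-1,3-diol | OCC(CC=C(C)C)(CC=C(C)C)CO
F2 | step 10 | 3-[(4-methoxybenzyl)oxy]-2,2-bis(3-methylbut-2-en-1-yl)propan-1-ol | COc1ccc(COCC(CC=C(C)C)(CC=C(C)C)CO)cc1
F3 | step 10 | 3-[(4-methoxybenzyl)oxy]-2,2-bis(3-methylbut-2-en-1-yl)propanal | COc1ccc(COCC(CC=C(C)C)(CC=C(C)C)C=O)cc1
F4 | step 10 | (7R,9R)-7-(tert-butyldimethylsilyloxy)-1-[(4-methoxybenzyl)oxy]-2,2-bis(3-methylbut-2-en-1-yl)-9-phenyl-9-(triethylsilyloxy)non-4-yn-3-ol (C3 epimers) | COc1ccc(COCC(CC=C(C)C)(CC=C(C)C)C(O)C#CC[C@@H](O[Si](C)(C)C(C)(C)C)C[C@@H](O[Si](CC)(CC)CC)c2ccccc2)cc1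
F5 | step 10 | (7R,9R)-7-(tert-butyldimethylsilyloxy)-1-[(4-methoxybenzyl)oxy]-2,2-bis(3-methylbut-2-en-1-yl)-9-phenyl-9-(triethylsilyloxy)non-4-yn-3-one | COc1ccc(COCC(CC=C(C)C)(CC=C(C)C)C(=O)C#CC[C@@H](O[Si](C)(C)C(C)(C)C)C[C@@H](O[Si](CC)(CC)CC)c2ccccc2)cc1
F6 | step 10 | (4E,7S,9R)-7-(tert-butyldimethylsilyloxy)-5-methoxy-1-[(4-methoxybenzyl)oxy]-2,2-bis(3-methylbut-2-en-1-yl)-9-phenyl-9-(triethylsilyloxy)non-4-en-3-one | COc1ccc(COCC(CC=C(C)C)(CC=C(C)C)C(=O)/C=C(/OC)C[C@@H](O[Si](C)(C)C(C)(C)C)C[C@@H](O[Si](CC)(CC)CC)c2ccccc2)cc1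
F7 | step 10 | (4E,7S,9R)-7-(tert-butyldimethylsilyloxy)-1-hydroxy-5-methoxy-2,2-bis(3-methylbut-2-en-1-yl)-9-phenyl-9-(triethylsilyloxy)non-4-en-3-one | OCC(CC=C(C)C)(CC=C(C)C)C(=O)/C=C(/OC)C[C@@H](O[Si](C)(C)C(C)(C)C)C[C@@H](O[Si](CC)(CC)CC)c1ccccc1
F8 | step 10 | (4E,7S,9R)-7-(tert-butyldimethylsilyloxy)-5-methoxy-2,2-bis(3-methylbut-2-en-1-yl)-3-oxo-9-phenyl-9-(triethylsilyloxy)non-4-enal | O=CC(CC=C(C)C)(CC=C(C)C)C(=O)/C=C(/OC)C[C@@H](O[Si](C)(C)C(C)(C)C)C[C@@H](O[Si](CC)(CC)CC)c1ccccc1
F9 | step 10 | 5-hydroxy-3-methoxy-6,6-bis(3-methylbut-2-en-1-yl)-4-[(1S,3R)-1-(tert-butyldimethylsilyloxy)-3-phenyl-3-(triethylsilyloxy)propyl]cyclohex-2-en-1-one (ring diastereomers) | COC1=CC(=O)C(CC=C(C)C)(CC=C(C)C)C(O)C1[C@@H](O[Si](C)(C)C(C)(C)C)C[C@@H](O[Si](CC)(CC)CC)c1ccccc1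
F10 | step 6 | tert-butyl (R)-5-hydroxy-3-oxo-5-phenylpentanoate | CC(C)(C)OC(=O)CC(=O)C[C@@H](O)c1ccccc1
F11 | step 6 | tert-butyl (3S,5R)-3,5-dihydroxy-5-phenylpentanoate | CC(C)(C)OC(=O)C[C@@H](O)C[C@@H](O)c1ccccc1
F12 | step 6 | (4S,6R)-4-hydroxy-6-phenyltetrahydro-2H-pyran-2-one | O=C1C[C@@H](O)C[C@H](c2ccccc2)O1
F13 | step 6 | (4S,6R)-4-(tert-butyldimethylsilyloxy)-6-phenyltetrahydro-2H-pyran-2-one | O=C1C[C@@H](O[Si](C)(C)C(C)(C)C)C[C@H](c2ccccc2)O1
F14 | step 6 | (4S,6R)-4-(tert-butyldimethylsilyloxy)-6-phenyltetrahydro-2H-pyran-2-ol (anomers) | OC1C[C@@H](O[Si](C)(C)C(C)(C)C)C[C@H](c2ccccc2)O1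
F15 | step 6 | (1R,3R)-3-(tert-butyldimethylsilyloxy)-1-phenylhex-5-yn-1-ol | C#CC[C@@H](O[Si](C)(C)C(C)(C)C)C[C@@H](O)c1ccccc1
F16 | step 8 | methyl 2-formyl-5-methyl-2-(3-methylbut-2-en-1-yl)hex-4-enoate | COC(=O)C(CC=C(C)C)(CC=C(C)C)C=O
F17 | step 8 | methyl (7R,9R)-7-(tert-butyldimethylsilyloxy)-3-hydroxy-2,2-bis(3-methylbut-2-en-1-yl)-9-phenyl-9-(triethylsilyloxy)non-4-ynoate (C3 epimers) | COC(=O)C(CC=C(C)C)(CC=C(C)C)C(O)C#CC[C@@H](O[Si](C)(C)C(C)(C)C)C[C@@H](O[Si](CC)(CC)CC)c1ccccc1
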